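**Retrosynthetic overview** (locants follow the 1-benzofuran-2-one numbering of the target: O1, C2=O, C3=CH2, C3a, C4-OH, C5, C6, C7, C7a)
1. The C5 hydroxypropenyl group is traced back to an isopropenyl group (late Riley allylic hydroxylation of 19).
2. Key disconnection, one operation: C3a–C7a and C4–C5. Compound 19 comes from α-acyloxy aldehyde 15 (C7a, C7, C6 and the future C5 as a 2-methylprop-1-enyl arm) plus the two-carbon linchpin 5 (C3a is the γ-carbon of a 2-methoxycarbonyl allylboronate, C4 its acetal-masked aldehyde). The γ-lactone closes first, the cyclohexane second.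
3. Enabling feature: the cyclohexane holds two homoallylic-alcohol retrons that share the C3a–C4 bond, O1–C7a–C3a–C3(=CH2) in the lactone ring and HO–C4–C5–C(=CH2) at the side chain. C4 can therefore serve first as the γ-substituent of the allylboron reagent and then as the enophile for the alkene at C5.
4. Aldehyde 15 comes from (S)-glyceraldehyde acetonide 11 and (E)-dienylboronic acid 10: a closed-transition-state allylboration sets C7 and the quaternary C6, then the glyceraldehyde stereocentre is cut out by glycol cleavage. Acid 10 comes from ethyl but-2-ynoate and an alkenyl cuprate.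
5. Boronate 5 comes from the Baylis–Hillman adduct of methyl acrylate and glyoxal mono(dimethyl acetal).

Key step: step 10

Remark: the carbinol centre of 3 and 4 is racemic and is destroyed in step 3; 11, tetrahydroxydiboron and 60% aqueous 2 are taken as purchased.

**Step 1**
Reactants: 1 methyl acrylate; 2 2,2-dimethoxyacetaldehyde
Product: 3 methyl 3-hydroxy-4,4-dimethoxy-2-methylidenebutanoate (racemic)
Conditions: DABCO (0.5 equiv), 1,4-dioxane/H2O, rt
Reagents that add atoms: none
Why: Morita–Baylis–Hillman reaction; the DABCO–acrylate zwitterion adds to the electrophilic, non-enolisable glyoxal mono-acetal, and the racemic carbinol centre is erased in step 3.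

**Step 2**
Reactants: 3 methyl 3-hydroxy-4,4-dimethoxy-2-methylidenebutanoate
Product: 4 methyl 3-(acetyloxy)-4,4-dimethoxy-2-methylidenebutanoate (racemic)
Conditions: Ac2O, pyridine, DMAP (cat.), CH2Cl2, 0 °C to rt
Reagents that add atoms: acetic anhydride, CC(=O)OC(C)=O
Why: DMAP-catalysed O-acetylation turns the allylic hydroxyl into a leaving group for π-allyl formation.

**Step 3**
Reactants: 4 methyl 3-(acetyloxy)-4,4-dimethoxy-2-methylidenebutanoate
Product: 5 methyl (2E)-4,4-dimethoxy-2-[(4,4,5,5-tetramethyl-1,3,2-dioxaborolan-2-yl)methyl]but-2-enoate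
Conditions: B2pin2 (1.1 equiv), Pd2(dba)3 (2.5 mol%), THF, rt to 40 °C
Reagents that add atoms: bis(pinacolato)diboron, CC1(C)OB(OC1(C)C)B1OC(C)(C)C(C)(C)O1
Why: Miyaura-type allylic borylation of a Baylis–Hillman acetate; the 2-(methoxycarbonyl)allyl palladium intermediate is borylated at its CH2 terminus and should give the more stable trisubstituted alkene with the acetal carbon cis to CH2B, the geometry that later fixes C3a relative to C7a.

**Step 4**
Reactants: 6 ethyl but-2-ynoate; 7 (2-methylprop-1-en-1-yl)magnesium bromide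
Product: 8 ethyl (2E)-3,5-dimethylhexa-2,4-dienoate
Conditions: 7 (2.4 equiv), CuI (1.2 equiv), THF, −40 °C; then 6, −78 °C; aq. NH4Cl at −78 °C
Reagents that add atoms: none
Why: syn-carbocupration (cuprate conjugate addition) of the ynoate and low-temperature protonation of the α-cuprio ester should place the new alkenyl group trans to the ester, giving the 2E dienoate stereospecifically.

**Step 5**
Reactants: 8 ethyl (2E)-3,5-dimethylhexa-2,4-dienoate
Product: 9 (2E)-3,5-dimethylhexa-2,4-dien-1-ol
Conditions: i-Bu2AlH (2.2 equiv), CH2Cl2, −78 °C; aq. potassium sodium tartrate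
Reagents that add atoms: none
Why: 1,2-reduction of the ester by the aluminium hydride should leave both alkenes and the E geometry untouched.

**Step 6**
Reactants: 9 (2E)-3,5-dimethylhexa-2,4-dien-1-ol
Product: 10 [(2E)-3,5-dimethylhexa-2,4-dien-1-yl]boronic acid
Conditions: B2(OH)4 (1.2 equiv), Pd(MeCN)4(BF4)2 (2 mol%), DMSO/MeOH, rt, argon; extractive work-up, used at once
Reagents that add atoms: tetrahydroxydiboron, OB(O)B(O)O
Why: palladium-catalysed direct borylation of an allylic alcohol with diboronic acid should exchange OH for B(OH)2 at the primary terminus with retention of the trisubstituted alkene geometry, as known for geraniol and nerol.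

**Step 7**
Reactants: 10 [(2E)-3,5-dimethylhexa-2,4-dien-1-yl]boronic acid; 11 (4S)-2,2-dimethyl-1,3-dioxolane-4-carbaldehyde
Product: 12 (1R,2S)-1-[(4S)-2,2-dimethyl-1,3-dioxolan-4-yl]-2-ethenyl-2,4-dimethylpent-3-en-1-ol
Conditions: CH2Cl2, 3 Å MS, 0 °C to rt; aq. NaHCO3
Reagents that add atoms: none
Why: allylboration through a closed Zimmerman–Traxler chair; γ-attack creates the quaternary carbon (future C6) with methyl syn and the 2-methylprop-1-enyl arm anti to the new hydroxyl as the E geometry dictates, while Felkin–Anh (Cornforth) control by the dioxolane centre of 11 selects the aldehyde face and should fix the future C7 as R.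

**Step 8**
Reactants: 12 (1R,2S)-1-[(4S)-2,2-dimethyl-1,3-dioxolan-4-yl]-2-ethenyl-2,4-dimethylpent-3-en-1-ol
Product: 13 (1R,2S)-1-[(4S)-2,2-dimethyl-1,3-dioxolan-4-yl]-2-ethenyl-2,4-dimethylpent-3-en-1-yl 2-methylpropanoate
Conditions: (i-PrCO)2O (2 equiv), Et3N, DMAP (0.2 equiv), CH2Cl2, rt to 40 °C
Reagents that add atoms: 2-methylpropanoic anhydride, CC(C)C(=O)OC(=O)C(C)C
Why: DMAP-catalysed (Steglich-type) acylation of the only free hydroxyl installs the isobutyrate of the target before any other hydroxyl exists.

**Step 9**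
Reactants: 13 (1R,2S)-1-[(4S)-2,2-dimethyl-1,3-dioxolan-4-yl]-2-ethenyl-2,4-dimethylpent-3-en-1-yl 2-methylpropanoate
Product: 15 (2R,3S)-3-ethenyl-3,5-dimethyl-1-oxohex-4-en-2-yl 2-methylpropanoate, via diol 14 (not isolated)
Conditions: H5IO6 (1.5 equiv), EtOAc, rt
Reagents that add atoms: none
Why: periodic acid hydrolyses the terminal acetonide and cleaves the freed 1,2-diol in the same flask (glycol cleavage), which removes the relay stereocentre and unveils the α-acyloxy aldehyde without base, so the adjacent centre should not epimerise.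

**Step 10**
Reactants: 15 (2R,3S)-3-ethenyl-3,5-dimethyl-1-oxohex-4-en-2-yl 2-methylpropanoate; 5 methyl (2E)-4,4-dimethoxy-2-[(4,4,5,5-tetramethyl-1,3,2-dioxaborolan-2-yl)methyl]but-2-enoate
Product: 19 (3aS,4R,5S,6S,7R,7aS)-6-ethenyl-4-hydroxy-6-methyl-3-methylidene-2-oxo-5-(prop-1-en-2-yl)octahydro-1-benzofuran-7-yl 2-methylpropanoate, via borate adduct 16 (not isolated), via lactone acetal 17 (not isolated), via lactone aldehyde 18 (not isolated)
Conditions: 5 (1.3 equiv), Sc(OTf)3 (10 mol%), CH2Cl2, −20 °C to rt; then H2O (3 equiv) into the same flask, 0 °C to rt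
Reagents that add atoms: water, O
Why: Proposed new method: one charge of Sc(OTf)3 is asked to run in sequence three events that are each precedented only on their own, namely Lewis-acid-catalysed allylboration of an aldehyde by a 2-alkoxycarbonyl allylboronate with lactonisation (the closest known reaction type), metal-triflate hydrolysis of a dimethyl acetal, and the type 1 intramolecular carbonyl-ene cyclisation known from citronellal to isopulegol. Boronate 5 adds to the Sc-activated aldehyde of 15 through a closed six-membered chair transition state (new bond C3a–C7a, borate 16), the borate oxygen then attacks the methyl ester (5-exo-trig lactonisation, loss of MeOBpin) to close the γ-lactone 17, water releases aldehyde 18, and its Sc-bound carbonyl carbon is attacked by the proximal carbon of the 2-methylprop-1-enyl group while an allylic methyl hydrogen passes to oxygen (new bond C4–C5; cyclohexane closed 6-exo with respect to the alkene through a chair). C7a is set by Felkin–Anh (Cornforth) addition anti to the C7 acyloxy group, and C3a by the boronate geometry, because the acetal carbon is cis to CH2B (Z-crotyl-type) and such reagents give the syn adduct, which is the cis-fused lactone. C4 and C5 are set in the ene chair, in which the carbonyl oxygen and the alkene arm are equatorial next to the equatorial C3a acrylate carbon, C7 ester and C6 vinyl group (C6 methyl and O1 axial), so that the C4 hydroxyl should come out trans to both neighbours as in isopulegol. The step needs chemoselectivity between two aldehydes and among three alkenes: the C4 aldehyde stays an electron-poor acetal until 15 is consumed and water is admitted, and once free it can reach only the trisubstituted alkene in a six-membered array, since the vinyl group has no allylic hydrogen and the acrylate is electron-poor.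

**Step 11**
Reactants: 19 (3aS,4R,5S,6S,7R,7aS)-6-ethenyl-4-hydroxy-6-methyl-3-methylidene-2-oxo-5-(prop-1-en-2-yl)octahydro-1-benzofuran-7-yl 2-methylpropanoate
Product: 20 (3aS,4R,5S,6S,7R,7aS)-6-ethenyl-4-hydroxy-5-(3-hydroxyprop-1-en-2-yl)-6-methyl-3-methylidene-2-oxo-octahydro-1-benzofuran-7-yl 2-methylpropanoate
Conditions: SeO2 (0.3 equiv), t-BuOOH (2 equiv, in decane), CH2Cl2, 0 °C to rt
Reagents that add atoms: selenium dioxide, O=[Se]=O (oxygen carrier); tert-butyl hydroperoxide, CC(C)(C)OO (terminal oxidant)
Why: Riley allylic oxidation (ene reaction at the terminal carbon of the isopropenyl group, then [2,3]-sigmatropic shift) should give the primary allylic alcohol, because the acrylate is electron-poor, the vinyl group has no allylic hydrogen and the ring C5–H is hindered and poorly aligned; no stereocentre is formed.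

**Compound list**
1 | methyl acrylate | C=CC(=O)OC | starting material
2 | 2,2-dimethoxyacetaldehyde | COC(OC)C=O | starting material
3 | methyl 3-hydroxy-4,4-dimethoxy-2-methylidenebutanoate (racemic) | COC(=O)C(=C)C(O)C(OC)OC | intermediate
4 | methyl 3-(acetyloxy)-4,4-dimethoxy-2-methylidenebutanoate (racemic) | COC(=O)C(=C)C(OC(C)=O)C(OC)OC | intermediate
5 | methyl (2E)-4,4-dimethoxy-2-[(4,4,5,5-tetramethyl-1,3,2-dioxaborolan-2-yl)methyl]but-2-enoate (acetal carbon cis to CH2B) | COC(OC)/C=C(/C(=O)OC)CB1OC(C)(C)C(C)(C)O1 | intermediate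
6 | ethyl but-2-ynoate | CC#CC(=O)OCC | starting material
7 | (2-methylprop-1-en-1-yl)magnesium bromide | CC(C)=C[Mg]Br | starting material
8 | ethyl (2E)-3,5-dimethylhexa-2,4-dienoate | CCOC(=O)/C=C(/C=C(C)C)C | intermediate
9 | (2E)-3,5-dimethylhexa-2,4-dien-1-ol | OC/C=C(/C=C(C)C)C | intermediate
10 | [(2E)-3,5-dimethylhexa-2,4-dien-1-yl]boronic acid | OB(O)C/C=C(/C=C(C)C)C | intermediate
11 | (4S)-2,2-dimethyl-1,3-dioxolane-4-carbaldehyde ((S)-glyceraldehyde acetonide) | O=C[C@@H]1COC(C)(C)O1 | starting material
12 | (1R,2S)-1-[(4S)-2,2-dimethyl-1,3-dioxolan-4-yl]-2-ethenyl-2,4-dimethylpent-3-en-1-ol | C=C[C@@](C)(C=C(C)C)[C@@H](O)[C@@H]1COC(C)(C)O1 | intermediate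
13 | (1R,2S)-1-[(4S)-2,2-dimethyl-1,3-dioxolan-4-yl]-2-ethenyl-2,4-dimethylpent-3-en-1-yl 2-methylpropanoate | C=C[C@@](C)(C=C(C)C)[C@@H](OC(=O)C(C)C)[C@@H]1COC(C)(C)O1 | intermediate
14 | (2S,3R,4S)-4-ethenyl-1,2-dihydroxy-4,6-dimethylhept-5-en-3-yl 2-methylpropanoate (diol, not isolated) | C=C[C@@](C)(C=C(C)C)[C@@H](OC(=O)C(C)C)[C@@H](O)CO | intermediate
15 | (2R,3S)-3-ethenyl-3,5-dimethyl-1-oxohex-4-en-2-yl 2-methylpropanoate | C=C[C@@](C)(C=C(C)C)[C@@H](OC(=O)C(C)C)C=O | intermediate
16 | methyl (3R,4S,5R,6S)-3-(dimethoxymethyl)-6-ethenyl-6,8-dimethyl-2-methylidene-5-[(2-methylpropanoyl)oxy]-4-[(4,4,5,5-tetramethyl-1,3,2-dioxaborolan-2-yl)oxy]non-7-enoate (borate adduct, not isolated) | C=C[C@@](C)(C=C(C)C)[C@@H](OC(=O)C(C)C)[C@@H](OB1OC(C)(C)C(C)(C)O1)[C@H](C(OC)OC)C(=C)C(=O)OC | intermediate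
17 | (1R,2S)-1-[(2S,3R)-3-(dimethoxymethyl)-4-methylidene-5-oxooxolan-2-yl]-2-ethenyl-2,4-dimethylpent-3-en-1-yl 2-methylpropanoate (cis-lactone acetal, not isolated) | C=C[C@@](C)(C=C(C)C)[C@@H](OC(=O)C(C)C)[C@H]1OC(=O)C(=C)[C@H]1C(OC)OC | intermediate
18 | (1R,2S)-2-ethenyl-1-[(2S,3R)-3-formyl-4-methylidene-5-oxooxolan-2-yl]-2,4-dimethylpent-3-en-1-yl 2-methylpropanoate (lactone aldehyde, not isolated) | C=C[C@@](C)(C=C(C)C)[C@@H](OC(=O)C(C)C)[C@H]1OC(=O)C(=C)[C@H]1C=O | intermediate
19 | (3aS,4R,5S,6S,7R,7aS)-6-ethenyl-4-hydroxy-6-methyl-3-methylidene-2-oxo-5-(prop-1-en-2-yl)octahydro-1-benzofuran-7-yl 2-methylpropanoate | C=C[C@@]1(C)[C@H](C(C)=C)[C@@H](O)[C@@H]2C(=C)C(=O)O[C@@H]2[C@@H]1OC(=O)C(C)C | intermediate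
20 | (3aS,4R,5S,6S,7R,7aS)-6-ethenyl-4-hydroxy-5-(3-hydroxyprop-1-en-2-yl)-6-methyl-3-methylidene-2-oxo-octahydro-1-benzofuran-7-yl 2-methylpropanoate | C=C[C@@]1(C)[C@H](C(=C)CO)[C@@H](O)[C@@H]2C(=C)C(=O)O[C@@H]2[C@@H]1OC(=O)C(C)C | target

**Step count**
Total: 11 steps. Longest linear sequence: 8 steps (steps 4 to 11); boronate 5 is made in 3 steps (steps 1 to 3).

**Steps most likely to fail**

Step 10 (proposed domino). Possible failures as processes:
- premature ionisation of the acetal of 17 under the anhydrous Lewis acid, so that the ring closes through the methyl oxocarbenium ion and C4 ends as a methyl ether;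
- epimerisation at C3a, or migration of the exocyclic alkene into conjugation, in aldehyde 18 before ring closure;
- hydration of the developing tertiary cation once water is present;
- acyl migration from the C7 oxygen or translactonisation towards the C4 oxygen.

Fallback, known reactions only and stepwise. Corey–Kim bromination of 3 (NBS, Me2S, CH2Cl2, 0 °C) should give methyl (2Z)-2-(bromomethyl)-4,4-dimethoxybut-2-enoate F1. Indium-mediated Barbier allylation of 15 with F1 (In, THF/H2O, rt), which for this reagent class and O-protected α-oxy aldehydes is syn- and Felkin-selective, should give the hydroxy ester methyl (3R,4S,5R,6S)-3-(dimethoxymethyl)-6-ethenyl-4-hydroxy-6,8-dimethyl-2-methylidene-5-[(2-methylpropanoyl)oxy]non-7-enoate F2. TsOH (cat., CH2Cl2) then closes the lactone to 17, now isolated. Aqueous trifluoroacetic acid (CHCl3, 0 °C) hydrolyses the acetal to 18, which is treated at once with Me2AlCl (CH2Cl2, −78 °C) for the carbonyl-ene closure. The fallback sets out from 3 and 15 and comes back to the route at 19.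

Step 11. Possible failures as processes: over-oxidation of the new allylic alcohol to the enal, competing oxidation at the ring C5–H, or slow conversion. Fallback: Schenck ene photooxygenation of 19 (O2, tetraphenylporphyrin, visible light, CH2Cl2, 0 °C) should give the allylic hydroperoxide (3aS,4R,5S,6S,7R,7aS)-6-ethenyl-5-(3-hydroperoxyprop-1-en-2-yl)-4-hydroxy-6-methyl-3-methylidene-2-oxo-octahydro-1-benzofuran-7-yl 2-methylpropanoate F3, which is reduced with PPh3 (CH2Cl2, 0 °C). The fallback sets out from 19 and comes back at 20.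

Step 7. Possible failures as processes: oxidative or protolytic loss of the boronic acid, or erosion of its E geometry before addition (which would invert C6 relative to C7), and insufficient Felkin facial selectivity. Fallback: 9 is converted with methyl chloroformate and pyridine (CH2Cl2, 0 °C) into methyl (2E)-3,5-dimethylhexa-2,4-dien-1-yl carbonate F4. Miyaura-type allylic borylation (B2pin2, Pd2(dba)3 cat., THF, 50 °C) then gives the bench-stable, purifiable 2-[(2E)-3,5-dimethylhexa-2,4-dien-1-yl]-4,4,5,5-tetramethyl-1,3,2-dioxaborolane F5. This ester is added thermally to 11 (toluene, 50 °C; triethanolamine work-up) through the same chair transition state. The fallback sets out from 9 and comes back at 12.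

**Further compounds**
F1 | step 10 | methyl (2Z)-2-(bromomethyl)-4,4-dimethoxybut-2-enoate | COC(OC)/C=C(/C(=O)OC)CBr
F2 | step 10 | methyl (3R,4S,5R,6S)-3-(dimethoxymethyl)-6-ethenyl-4-hydroxy-6,8-dimethyl-2-methylidene-5-[(2-methylpropanoyl)oxy]non-7-enoate | C=C[C@@](C)(C=C(C)C)[C@@H](OC(=O)C(C)C)[C@@H](O)[C@H](C(OC)OC)C(=C)C(=O)OC
F3 | step 11 | (3aS,4R,5S,6S,7R,7aS)-6-ethenyl-5-(3-hydroperoxyprop-1-en-2-yl)-4-hydroxy-6-methyl-3-methylidene-2-oxo-octahydro-1-benzofuran-7-yl 2-methylpropanoate | C=C[C@@]1(C)[C@H](C(=C)COO)[C@@H](O)[C@@H]2C(=C)C(=O)O[C@@H]2[C@@H]1OC(=O)C(C)C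
F4 | step 7 | methyl (2E)-3,5-dimethylhexa-2,4-dien-1-yl carbonate | COC(=O)OC/C=C(/C=C(C)C)C
F5 | step 7 | 2-[(2E)-3,5-dimethylhexa-2,4-dien-1-yl]-4,4,5,5-tetramethyl-1,3,2-dioxaborolane | CC(C)=C/C(C)=C/CB1OC(C)(C)C(C)(C)O1
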